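Late in the east run double product stood clear of the scatter, so I began there, working with the fraction of substrate left, a, and not with the fraction made.

| setting | east | south-east | flask |
|---|---|---|---|
| substrate | 0.050 M | 0.11 M | 0.074 M |
| partner | 0.111 M (fed, over 25 min) | 0.111 M (fed, over 25 min) | 0.111 M (fed, over 25 min) |
| scavenger | 0.0592 M | 0.0592 M | 0.0592 M |
| remark | run made earlier; the fed solution adds 0.20 times the starting volume | run made earlier; the fed solution adds 0.20 times the starting volume | the fed solution adds 0.20 times the starting volume |
| time |  |  | 2.0 d |

| run | time / h | double product / % | single product / % | substrate / % |
|---|---|---|---|---|
| east | 2.50 | 0.1 | 14.9 | 84.8 |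
| east | 8.00 | 1.4 | 38.9 | 60.1 |
| east | 12.0 | 2.6 | 49.3 | 48.1 |
| east | 20.0 | 5.3 | 62.2 | 31.6 |
| east | 30.0 | 8.9 | 71.3 | 20.1 |
| south-east | 2.50 | 0.6 | 14.2 | 84.3 |
| south-east | 8.00 | 0.8 | 34.3 | 63.8 |
| south-east | 12.0 | 1.0 | 43.8 | 54.2 |
| south-east | 20.0 | 3.5 | 53.4 | 40.2 |
| south-east | 30.0 | 4.5 | 61.4 | 30.6 |

(readings scatter by 0.5 percentage points)

- amounts and yields of released group count idle adduct too
- charges are per starting volume, the dose included; the dosed solution carries all of it
- reactions considered so far: substrate + partner -> single product + released group; substrate + released group <-> idle adduct; scavenger + released group -> scavenged by-product; partner + single product -> double product + released group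

- the species that holds most of what was charged as substrate, at 2.0 d (single product / double product / substrate)
- the largest share itself, whichever of these holds it, in percent of the substrate charged

Substrate goes to single product and single product to double product, each step taking partner, so partner cancels in the ratio of their rates and a can serve as the clock. Single product then follows (a^s − a)/(1 − s), and for small s double product follows s(ln(1/a) − (1 − a)). The last east reading gave s = 0.110, the selectivity factor, the rate constant of the step to double product over that of the step to single product.

For a in the flask I needed hours. The dose of 25 min was short beside 2.0 d, so I took partner as present at once and counted its use by the first step: a = (B − A)/(B·exp(k(B − A)t) − A), with A and B the charges of substrate and partner. The last east reading gave k = 0.633 M⁻¹ h⁻¹ per starting volume, so I reckoned a = 13.8% for the flask and single product at 74.8%.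

The weak link was the partner taken by the step to double product. Charging half of the double product against B, in the east run and in my reckoning for the flask, moved a to 14.7% and single product to 74.4%, and I committed to that figure, with single product ahead of substrate and double product.

The forecast said single product at 74%, between 69% and 78%, its grounds opening with “The mass balance closes in the east run”.

The flask gave single product at 73.4%, inside that range, with substrate at 14.3% and double product at 11.1%.

    substrate + partner → single product + released group (k = 0.0129 M⁻¹ min⁻¹)
    substrate + released group ⇌ idle adduct, settled at all times (K = 9.60 M⁻¹)
    scavenger + released group → scavenged by-product (k = 1.27 M⁻¹ min⁻¹)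
    partner + single product → double product + released group (k = 0.00148 M⁻¹ min⁻¹)

At 2.00 d the step to single product in the flask still used partner 1.7 times as fast as the step to double product, and substrate over s times single product, the same ratio reckoned with my s, came to 1.77. In the flask left until 8.00 d that same ratio had fallen to 0.235, and single product stood at 67.5%, lower than the 73.4% at 2.00 d.

All runs come from a simulation for an exercise; scatter was added.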